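We read this flask at 60 h, and the eta run is this same flask, followed so far up to 40.0 h.

- eta: L 0.25 M; D 3 equiv; the very flask that is asked about, followed so far
- flask: L 0.25 M; D 3.00 equiv; time 2.5 d

eta run (percent of the L charged)

| time / h | G / % | L / % |
|---|---|---|
| 2.50 | 5.2 | 91.3 |
| 8.00 | 8.2 | 79.9 |
| 12.0 | 10.6 | 73.7 |
| 20.0 | 10.9 | 62.4 |
| 30.0 | 12.0 | 50.0 |
| 40.0 | 13.9 | 36.6 |

(standard deviation of a reading: 0.5 percentage points)

- south-east: at 2.5 d take out 90% of the G then present, then wait 5.0 d
- north-east: change nothing and wait 5.0 d more
- west: at 2.5 d add D, 100% of the amount charged, then wait 5.0 d

- G, in percent of the L first charged, at 2.5 d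
- what to do for the largest gain in G; "none" if nothing gains more than 2 percentage points (south-east / north-east / west / none)
- G present, with what was taken out counted in, in percent of the L first charged, after south-east
- G present, with what was taken out counted in, in percent of the L first charged, after north-east

- L is a solid; its amount is given per volume of the solution
- removed G is counted in
- at the start none of L is in solution
- additions bring no volume worth counting

We start with the main step on its own: L dissolves and each L lost becomes G. After a small early burst, the readings of cL fall steadily, by a fraction 0.01353 h⁻¹ of the charge. So L should stand near 9.54% at 60 h, and G near 90.5%. The readings refuse this: at 40.0 h, L has lost 63.4% of its charge, but G stands at 13.9%.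

Next we add a loss of D. Read from the first reading and from the stretch between 20.0 h and 40.0 h, with their scatter, the rate of G ends 13.9 times lower than it began, while the fall of L stays steady after its burst. At one D for each G, G has used 4.63% of the D charged, so we suppose that D goes mainly by a route of its own. We count doublings of time, and G gains about 2.2 percentage points on each. Our own figure for now is therefore 15.2%.

Then we add the end of the solid. Our quantity is 7.05 h, the solid's time left: L present divided by its steady fall. It is shorter than the wait of 120 h, and we count no G after it. Over that time, north-east gains 0.35 points, which is less than 2 points. We lay the slowing on D and not on G, so we expect south-east to gain the same, and both end near 15.5%. A full dose of D should restart the run for that time. The reading of G at 8.00 h, the nearest in time, suggests a gain of about 8.2 points. We commit to west.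

The forecast gives 15% now, 19% after south-east and 14% after north-east, and it picks south-east. On west it says: “D is still in excess, so adding it should do little”.

The flask gives 14.5% now and 14.9% after both south-east and north-east, each a gain of 0.47 points. West gains 8.9 points, the most, so the answer is west. In this flask at 60.0 h, D, the limiting reagent here, stands at 0.53% of its charge.

    2 D → E (k = 0.0170 L mol⁻¹ min⁻¹)
    Z + D → G (k = 0.0420 L mol⁻¹ min⁻¹)
    L ⇌ Z, rate k3*(cs3 - [Z]) while solid is left; crystals form when [Z] > cs3 (solubility = 9.50 mM, k = 0.0550 min⁻¹)
    2 Z → Q (k = 0.350 L mol⁻¹ min⁻¹)

The flask holds 11.1% of L at 60.0 h, so our 7.05 h becomes 8.20 h. The neighbour flask has 0.062 M of L, with the same equivalents. At the same fall of 0.003383 M h⁻¹, its whole charge lasts 18.3 h, less than 60 h. In that flask at 60.0 h, L, solid and dissolved, is down to 0.38% of its charge, D stands at 3.8% of its own, and G reaches 29.9%.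

(The readings were computed on assumed constants.)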